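**Plan**
- Cuts: C11=C12 and C11'=C12' (two Wittig reactions on the C10 dialdehyde), C8–C9 (alkyne–ynoate addition), C7'=C8' (Horner–Wadsworth–Emmons) and, in the acetylenic ring, the C5=C6 bond.
- Enabling feature: in the cyclohexene ring C1–C6, C6 is propargylic to C7≡C8 and flanked by the quaternary C1, while C5 carries the methyl group. An open-chain C5 methyl ketone bearing a C6 propargylic acetate can therefore be closed by turning C6 into an allenyl-metal nucleophile; dehydration then gives the tetrasubstituted enyne.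
- Forward order: acyclic C1–C8 chain from (R)-epichlorohydrin, ring closure (step 7), dehydration, growth to a C15 phosphonium salt. The diol ring is bought as β-cyclocitral, extended to a second C15 salt, joined to the C10 dialdehyde and then to the acetylenic salt; desilylation is last.
- Stereochemistry: C3 from (R)-epichlorohydrin; C6' from Sharpless epoxidation and C5' by inversion on epoxide hydrolysis (trans-diol). The C6 epimers formed on the way converge. E-olefins come from syn-hydroalkynylation, Horner–Wadsworth–Emmons olefination and thermal equilibration after each Wittig step.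

Key step: step 7

Remark: positions are given in carotenoid numbering (ring C1–C6, chain C7–C15, primed numbers for the diol half); the all-E geometry of the given structure is taken as the wanted one and all numbered starting materials are assumed to be catalogue compounds.

**Route**

Step 1
Reactants: 1 (R)-epichlorohydrin; 2 isopropenylmagnesium bromide
Product: 3 (R)-1-chloro-4-methylpent-4-en-2-ol
Conditions: CuI (10 mol%), THF, −40 °C → 0 °C; then H2O
Reagents that add atoms: none
Why: Copper-catalysed Grignard opening of the epoxide at its unsubstituted carbon does not touch the stereocentre, so the (R) configuration of 1 becomes C3 of the target.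

Step 2
Reactants: 3 (R)-1-chloro-4-methylpent-4-en-2-ol; 4 isobutyronitrile
Product: 6 (R)-4-hydroxy-2,2,6-trimethylhept-6-enenitrile, via (R)-2-(2-methylallyl)oxirane 5 (not isolated)
Conditions: 4 (2.5 equiv), LiN(i-Pr)2 (2.5 equiv), THF, −78 °C; then 3, −78 °C → rt; then H2O at 0 °C
Reagents that add atoms: none
Why: The lithium alkoxide of 3 closes to the terminal epoxide 5 and the lithiated nitrile opens it at the primary carbon (nitrile-anion epoxide alkylation), which installs the quaternary C1 next to the future C6 without touching C3.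

Step 3
Reactants: 6 (R)-4-hydroxy-2,2,6-trimethylhept-6-enenitrile
Product: 7 (R)-4-[(tert-butyldiphenylsilyl)oxy]-2,2,6-trimethylhept-6-enenitrile
Conditions: t-BuPh2SiCl, imidazole, DMF, rt
Reagents that add atoms: tert-butyl(chloro)diphenylsilane, CC(C)(C)[Si](Cl)(c1ccccc1)c1ccccc1
Why: Standard silylation of the secondary alcohol; the bulky diphenylsilyl ether is chosen because it must survive hydride, ozone, SmI2 and the acidic dehydration of step 8.

Step 4
Reactants: 7 (R)-4-[(tert-butyldiphenylsilyl)oxy]-2,2,6-trimethylhept-6-enenitrile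
Product: 9 (R)-4-[(tert-butyldiphenylsilyl)oxy]-2,2,6-trimethylhept-6-enal, via aluminium aldimine 8 (not isolated)
Conditions: i-Bu2AlH (1.5 equiv), toluene, −78 °C → 0 °C; then aq. tartaric acid, rt
Reagents that add atoms: water, O
Why: Partial reduction of the hindered tertiary nitrile stops at the aluminium aldimine, which hydrolyses to the neopentyl aldehyde (nitrile-to-aldehyde reduction).

Step 5
Reactants: 9 (R)-4-[(tert-butyldiphenylsilyl)oxy]-2,2,6-trimethylhept-6-enal; 10 ethynyltrimethylsilane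
Product: 12 (6R)-6-[(tert-butyldiphenylsilyl)oxy]-4,4,8-trimethyl-1-(trimethylsilyl)non-8-en-1-yn-3-yl acetate (both C3 epimers), via lithium propargylic alkoxide 11 (not isolated)
Conditions: 10, n-BuLi, THF, −78 °C; then 9; then Ac2O, −78 °C → rt
Reagents that add atoms: acetic anhydride, CC(=O)OC(C)=O
Why: Acetylide addition to the aldehyde and O-acylation of the resulting alkoxide in the same flask give the propargylic acetate; the new carbinol centre (future C6) is formed without control, which is acceptable because both epimers converge in steps 7 and 8.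

Step 6
Reactants: 12 (6R)-6-[(tert-butyldiphenylsilyl)oxy]-4,4,8-trimethyl-1-(trimethylsilyl)non-8-en-1-yn-3-yl acetate
Product: 14 (6S)-6-[(tert-butyldiphenylsilyl)oxy]-4,4-dimethyl-8-oxo-1-(trimethylsilyl)non-1-yn-3-yl acetate (both C3 epimers), via ozonide 13 (not isolated)
Conditions: O3, CH2Cl2, −78 °C; then Me2S, −78 °C → rt
Reagents that add atoms: ozone, [O-][O+]=O
Why: Ozonolysis cleaves the electron-rich 1,1-disubstituted alkene much faster than the silyl-capped alkyne and reveals the C5 methyl ketone (the change of descriptor is only a change of CIP priority).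

Step 7
Reactants: 14 (6S)-6-[(tert-butyldiphenylsilyl)oxy]-4,4-dimethyl-8-oxo-1-(trimethylsilyl)non-1-yn-3-yl acetate
Product: 16 (5S)-5-[(tert-butyldiphenylsilyl)oxy]-1,3,3-trimethyl-2-[(trimethylsilyl)ethynyl]cyclohexan-1-ol (diastereomers at C1/C2), via allenylsamarium diiodide 15 (not isolated)
Conditions: Pd(PPh3)4 (5 mol%), SmI2 (2.5 equiv), THF, rt; then H2O
Reagents that add atoms: none
Why: Zerovalent palladium ionises the propargylic acetate by anti SN2' oxidative addition to a σ-allenyl complex of divalent palladium, which two equivalents of SmI2 reduce to the allenylsamarium 15 (trivalent samarium) with return of zerovalent palladium; 15 then adds through C6 to the C5 ketone in an SE2' fashion through a cyclic, metal-bridged transition state. The closest known reaction type is the palladium-catalysed, SmI2-mediated Barbier-type propargylation of ketones by propargylic esters, which is also known intramolecularly for 2-alkynylcycloalkanols. The six-membered ring C1–C6 closes in the 6-exo-trig mode (the C5=O bond is exocyclic to the new ring), helped by the gem-dimethyl group at C1 (Thorpe–Ingold effect), which also leaves the organopalladium intermediate without any β-hydrogen. The two new stereocentres C5 and C6 are not controlled and need not be, because both are erased in step 8, so both C6 epimers of 14 should converge while C3 is untouched. The step needs regioselectivity for C6 over C8 and chemoselectivity for the propargylic ester over the ketone: bonding through C8 would demand an eight-membered cyclic allene, and an unactivated dialkyl ketone is reduced by SmI2 in THF without additive far more slowly than the palladium-activated acetate.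

Step 8
Reactants: 16 (5S)-5-[(tert-butyldiphenylsilyl)oxy]-1,3,3-trimethyl-2-[(trimethylsilyl)ethynyl]cyclohexan-1-ol
Product: 17 tert-butyl{[(1R)-3,5,5-trimethyl-4-[(trimethylsilyl)ethynyl]cyclohex-3-en-1-yl]oxy}diphenylsilane
Conditions: p-TsOH·H2O (10 mol%), toluene, 80 °C
Reagents that add atoms: none
Why: Acid-catalysed E1 dehydration under equilibrating conditions sends every diastereomer of 16 through the same C5 cation, and the conjugated, tetrasubstituted C5=C6 enyne is the thermodynamic alkene isomer (as in a β-ionone-type ring), so the mixture should funnel into 17.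

Step 9
Reactants: 17 tert-butyl{[(1R)-3,5,5-trimethyl-4-[(trimethylsilyl)ethynyl]cyclohex-3-en-1-yl]oxy}diphenylsilane
Product: 18 tert-butyl{[(1R)-4-ethynyl-3,5,5-trimethylcyclohex-3-en-1-yl]oxy}diphenylsilane
Conditions: K2CO3 (0.2 equiv), MeOH/THF, rt
Reagents that add atoms: none
Why: Carbonate-catalysed methanolysis removes the alkynyl silyl group selectively; the silyl ether at C3 is stable to these conditions.

Step 10
Reactants: 18 tert-butyl{[(1R)-4-ethynyl-3,5,5-trimethylcyclohex-3-en-1-yl]oxy}diphenylsilane; 19 ethyl but-2-ynoate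
Product: 20 ethyl (2E)-5-[(4R)-4-[(tert-butyldiphenylsilyl)oxy]-2,6,6-trimethylcyclohex-1-en-1-yl]-3-methylpent-2-en-4-ynoate
Conditions: Pd(OAc)2 (3 mol%), tris(2,6-dimethoxyphenyl)phosphine (3 mol%), 19 (1.5 equiv), THF, rt
Reagents that add atoms: none
Why: Palladium-catalysed cross-addition of the terminal alkyne C–H bond across the ynoate (hydroalkynylation) is a syn addition with the alkynyl group going to the β-carbon, which sets the (9E) trisubstituted double bond.

Step 11
Reactants: 20 ethyl (2E)-5-[(4R)-4-[(tert-butyldiphenylsilyl)oxy]-2,6,6-trimethylcyclohex-1-en-1-yl]-3-methylpent-2-en-4-ynoate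
Product: 21 (2E)-5-[(4R)-4-[(tert-butyldiphenylsilyl)oxy]-2,6,6-trimethylcyclohex-1-en-1-yl]-3-methylpent-2-en-4-yn-1-ol
Conditions: i-Bu2AlH (2.5 equiv), CH2Cl2, −78 °C; aq. potassium sodium tartrate
Reagents that add atoms: none
Why: 1,2-Reduction of the conjugated ester to the allylic alcohol leaves the enyne geometry unchanged.

Step 12
Reactants: 21 (2E)-5-[(4R)-4-[(tert-butyldiphenylsilyl)oxy]-2,6,6-trimethylcyclohex-1-en-1-yl]-3-methylpent-2-en-4-yn-1-ol
Product: 23 [(2E)-5-[(4R)-4-[(tert-butyldiphenylsilyl)oxy]-2,6,6-trimethylcyclohex-1-en-1-yl]-3-methylpent-2-en-4-yn-1-yl]triphenylphosphonium bromide, via allylic bromide 22 (not isolated)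
Conditions: CBr4 (1.1 equiv), PPh3 (2.5 equiv), CH2Cl2, 0 °C → rt
Reagents that add atoms: triphenylphosphine, c1ccc(cc1)P(c1ccccc1)c1ccccc1; carbon tetrabromide, BrC(Br)(Br)Br
Why: Appel bromination of the primary allylic alcohol followed by SN2 quaternisation of triphenylphosphine in the same flask keeps the (9E) geometry, which an ionising acid route could scramble.

Step 13
Reactants: 24 β-cyclocitral
Product: 25 β-cyclogeraniol
Conditions: NaBH4, MeOH, 0 °C
Reagents that add atoms: none
Why: Hydride 1,2-reduction of the hindered enal gives the allylic alcohol needed to direct the epoxidation.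

Step 14
Reactants: 25 β-cyclogeraniol
Product: 26 [(1S,6S)-2,2,6-trimethyl-7-oxabicyclo[4.1.0]heptan-1-yl]methanol
Conditions: Ti(OiPr)4 (10 mol%), L-(+)-diethyl tartrate (12 mol%), t-BuOOH, 4 Å MS, CH2Cl2, −20 °C
Reagents that add atoms: tert-butyl hydroperoxide, CC(C)(C)OO
Why: Sharpless asymmetric epoxidation; with L-(+)-diethyl tartrate the oxygen should be delivered to the alkene face that gives the (1S,6S) epoxy alcohol (the same facial sense as geraniol to its 2S,3S epoxide), which fixes C6' and prepares C5' for inversion.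

Step 15
Reactants: 26 [(1S,6S)-2,2,6-trimethyl-7-oxabicyclo[4.1.0]heptan-1-yl]methanol
Product: 27 (1R,6S)-2,2,6-trimethyl-7-oxabicyclo[4.1.0]heptane-1-carbaldehyde
Conditions: Dess–Martin periodinane, CH2Cl2, 0 °C → rt
Reagents that add atoms: none
Why: Dess–Martin oxidation converts the primary epoxy alcohol to the aldehyde under conditions that leave the epoxide intact.

Step 16
Reactants: 27 (1R,6S)-2,2,6-trimethyl-7-oxabicyclo[4.1.0]heptane-1-carbaldehyde; 28 triethyl 3-methyl-4-phosphonocrotonate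
Product: 29 ethyl (2E,4E)-3-methyl-5-[(1R,6S)-2,2,6-trimethyl-7-oxabicyclo[4.1.0]heptan-1-yl]penta-2,4-dienoate
Conditions: 28, NaH, THF, 0 °C; then 27, 0 °C → rt
Reagents that add atoms: none
Why: Horner–Wadsworth–Emmons olefination with the vinylogous phosphonate should give the (7'E) double bond and mainly the (9'E) isomer, the minor (9'Z) isomer being removable by chromatography.

Step 17
Reactants: 29 ethyl (2E,4E)-3-methyl-5-[(1R,6S)-2,2,6-trimethyl-7-oxabicyclo[4.1.0]heptan-1-yl]penta-2,4-dienoate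
Product: 30 ethyl (2E,4E)-5-[(1R,2R)-1,2-dihydroxy-2,6,6-trimethylcyclohexyl]-3-methylpenta-2,4-dienoate
Conditions: HClO4 (aq., 5 mol%), THF/H2O, 0 °C → rt
Reagents that add atoms: water, O
Why: Acid-catalysed epoxide hydrolysis in which water attacks the methyl-bearing C5' with inversion, because positive charge at C6' is disfavoured by the attached electron-poor dienoate; C6' is retained and the trans (5'R,6'R) diol results.

Step 18
Reactants: 30 ethyl (2E,4E)-5-[(1R,2R)-1,2-dihydroxy-2,6,6-trimethylcyclohexyl]-3-methylpenta-2,4-dienoate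
Product: 31 (1R,2R)-1-[(1E,3E)-5-hydroxy-3-methylpenta-1,3-dien-1-yl]-2,6,6-trimethylcyclohexane-1,2-diol
Conditions: i-Bu2AlH (4 equiv), THF, −78 °C → 0 °C; aq. potassium sodium tartrate
Reagents that add atoms: none
Why: Hydride reduction of the dienoate to the allylic alcohol; the two tertiary hydroxyls only consume hydride.

Step 19
Reactants: 31 (1R,2R)-1-[(1E,3E)-5-hydroxy-3-methylpenta-1,3-dien-1-yl]-2,6,6-trimethylcyclohexane-1,2-diol
Product: 33 [(2E,4E)-5-[(1R,2R)-1,2-dihydroxy-2,6,6-trimethylcyclohexyl]-3-methylpenta-2,4-dien-1-yl]triphenylphosphonium bromide, via allylic bromide 32 (not isolated)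
Conditions: CBr4 (1.1 equiv), PPh3 (2.5 equiv), CH2Cl2, −20 °C → rt
Reagents that add atoms: triphenylphosphine, c1ccc(cc1)P(c1ccccc1)c1ccccc1; carbon tetrabromide, BrC(Br)(Br)Br
Why: Appel bromination is selective for the primary allylic hydroxyl over the two hindered tertiary ones, and in-situ trapping by triphenylphosphine under neutral conditions avoids acid-induced ionisation of the allylic C6' hydroxyl.

Step 20
Reactants: 33 [(2E,4E)-5-[(1R,2R)-1,2-dihydroxy-2,6,6-trimethylcyclohexyl]-3-methylpenta-2,4-dien-1-yl]triphenylphosphonium bromide; 34 (2E,4E,6E)-2,7-dimethylocta-2,4,6-trienedial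
Product: 36 (2E,4E,6E,8E,10E,12E)-13-[(1R,2R)-1,2-dihydroxy-2,6,6-trimethylcyclohexyl]-2,7,11-trimethyltrideca-2,4,6,8,10,12-hexaenal, via phosphorus ylide 35 (not isolated)
Conditions: 34 (3 equiv), NaOMe, CH2Cl2/MeOH, 0 °C → rt; then heptane, 70 °C
Reagents that add atoms: none
Why: Wittig olefination of the semi-stabilised ylide with an excess of the symmetrical dialdehyde should give the mono-adduct, and the new C11'=C12' bond, expected as an E/Z mixture, is equilibrated thermally to the unhindered E isomer.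

Step 21
Reactants: 23 [(2E)-5-[(4R)-4-[(tert-butyldiphenylsilyl)oxy]-2,6,6-trimethylcyclohex-1-en-1-yl]-3-methylpent-2-en-4-yn-1-yl]triphenylphosphonium bromide; 36 (2E,4E,6E,8E,10E,12E)-13-[(1R,2R)-1,2-dihydroxy-2,6,6-trimethylcyclohexyl]-2,7,11-trimethyltrideca-2,4,6,8,10,12-hexaenal
Product: 38 (3R,5'R,6'R)-3-[(tert-butyldiphenylsilyl)oxy]-7,8-didehydro-5',6'-dihydro-β,β-carotene-5',6'-diol (all-E), via phosphorus ylide 37 (not isolated)
Conditions: NaOMe, CH2Cl2/MeOH, 0 °C → rt; then heptane, 70 °C, dark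
Reagents that add atoms: none
Why: Wittig olefination forms C11=C12 and completes the C40 chain; gentle heating should convert the hindered 11Z isomer to the all-E polyene without disturbing the trisubstituted C9=C10 bond.

Step 22
Reactants: 38 (3R,5'R,6'R)-3-[(tert-butyldiphenylsilyl)oxy]-7,8-didehydro-5',6'-dihydro-β,β-carotene-5',6'-diol
Product: 39 (3R,5'R,6'R)-7,8-didehydro-5',6'-dihydro-β,β-carotene-3,5',6'-triol (all-E; the target)
Conditions: Bu4NF (3 equiv), THF, rt, dark
Reagents that add atoms: none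
Why: Fluoride cleavage of the silyl ether releases the C3 hydroxyl without touching the polyene or the diol.

**Compound list**

1 | (R)-epichlorohydrin | ClC[C@H]1CO1 | starting material
2 | isopropenylmagnesium bromide | CC(=C)[Mg]Br | starting material
3 | (R)-1-chloro-4-methylpent-4-en-2-ol | ClC[C@H](O)CC(C)=C | intermediate
4 | isobutyronitrile | CC(C)C#N | starting material
5 | (R)-2-(2-methylallyl)oxirane | CC(=C)C[C@@H]1CO1 | intermediate
6 | (R)-4-hydroxy-2,2,6-trimethylhept-6-enenitrile | N#CC(C)(C)C[C@H](O)CC(C)=C | intermediate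
7 | (R)-4-[(tert-butyldiphenylsilyl)oxy]-2,2,6-trimethylhept-6-enenitrile | N#CC(C)(C)C[C@H](O[Si](c1ccccc1)(c1ccccc1)C(C)(C)C)CC(C)=C | intermediate
8 | (R)-N-(diisobutylalumanyl)-4-[(tert-butyldiphenylsilyl)oxy]-2,2,6-trimethylhept-6-en-1-imine | CC(C)C[Al](CC(C)C)N=CC(C)(C)C[C@H](O[Si](c1ccccc1)(c1ccccc1)C(C)(C)C)CC(C)=C | intermediate
9 | (R)-4-[(tert-butyldiphenylsilyl)oxy]-2,2,6-trimethylhept-6-enal | O=CC(C)(C)C[C@H](O[Si](c1ccccc1)(c1ccccc1)C(C)(C)C)CC(C)=C | intermediate
10 | ethynyltrimethylsilane | C#C[Si](C)(C)C | starting material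
11 | lithium (6R)-6-[(tert-butyldiphenylsilyl)oxy]-4,4,8-trimethyl-1-(trimethylsilyl)non-8-en-1-yn-3-olate (both C3 epimers) | [Li+].[O-]C(C#C[Si](C)(C)C)C(C)(C)C[C@H](O[Si](c1ccccc1)(c1ccccc1)C(C)(C)C)CC(C)=C | intermediate
12 | (6R)-6-[(tert-butyldiphenylsilyl)oxy]-4,4,8-trimethyl-1-(trimethylsilyl)non-8-en-1-yn-3-yl acetate (both C3 epimers) | C[Si](C)(C)C#CC(OC(C)=O)C(C)(C)C[C@H](O[Si](c1ccccc1)(c1ccccc1)C(C)(C)C)CC(C)=C | intermediate
13 | (6S)-6-[(tert-butyldiphenylsilyl)oxy]-4,4-dimethyl-7-(3-methyl-1,2,4-trioxolan-3-yl)-1-(trimethylsilyl)hept-1-yn-3-yl acetate | C[Si](C)(C)C#CC(OC(C)=O)C(C)(C)C[C@H](O[Si](c1ccccc1)(c1ccccc1)C(C)(C)C)CC1(C)OCOO1 | intermediate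
14 | (6S)-6-[(tert-butyldiphenylsilyl)oxy]-4,4-dimethyl-8-oxo-1-(trimethylsilyl)non-1-yn-3-yl acetate (both C3 epimers) | C[Si](C)(C)C#CC(OC(C)=O)C(C)(C)C[C@H](O[Si](c1ccccc1)(c1ccccc1)C(C)(C)C)CC(C)=O | intermediate
15 | [(6S)-6-[(tert-butyldiphenylsilyl)oxy]-4,4-dimethyl-8-oxo-1-(trimethylsilyl)nona-1,2-dien-1-yl]samarium diiodide | CC(=O)C[C@@H](O[Si](c1ccccc1)(c1ccccc1)C(C)(C)C)CC(C)(C)C=C=C([Si](C)(C)C)[Sm](I)I | intermediate
16 | (5S)-5-[(tert-butyldiphenylsilyl)oxy]-1,3,3-trimethyl-2-[(trimethylsilyl)ethynyl]cyclohexan-1-ol (diastereomers at C1/C2) | CC1(O)C[C@@H](O[Si](c2ccccc2)(c2ccccc2)C(C)(C)C)CC(C)(C)C1C#C[Si](C)(C)C | intermediate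
17 | tert-butyl{[(1R)-3,5,5-trimethyl-4-[(trimethylsilyl)ethynyl]cyclohex-3-en-1-yl]oxy}diphenylsilane | CC1=C(C#C[Si](C)(C)C)C(C)(C)C[C@H](O[Si](c2ccccc2)(c2ccccc2)C(C)(C)C)C1 | intermediate
18 | tert-butyl{[(1R)-4-ethynyl-3,5,5-trimethylcyclohex-3-en-1-yl]oxy}diphenylsilane | CC1=C(C#C)C(C)(C)C[C@H](O[Si](c2ccccc2)(c2ccccc2)C(C)(C)C)C1 | intermediate
19 | ethyl but-2-ynoate | CC#CC(=O)OCC | starting material
20 | ethyl (2E)-5-[(4R)-4-[(tert-butyldiphenylsilyl)oxy]-2,6,6-trimethylcyclohex-1-en-1-yl]-3-methylpent-2-en-4-ynoate | CC1=C(C#C/C(C)=C/C(=O)OCC)C(C)(C)C[C@H](O[Si](c2ccccc2)(c2ccccc2)C(C)(C)C)C1 | intermediate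
21 | (2E)-5-[(4R)-4-[(tert-butyldiphenylsilyl)oxy]-2,6,6-trimethylcyclohex-1-en-1-yl]-3-methylpent-2-en-4-yn-1-ol | CC1=C(C#C/C(C)=C/CO)C(C)(C)C[C@H](O[Si](c2ccccc2)(c2ccccc2)C(C)(C)C)C1 | intermediate
22 | tert-butyl{[(1R)-4-[(3E)-5-bromo-3-methylpent-3-en-1-yn-1-yl]-3,5,5-trimethylcyclohex-3-en-1-yl]oxy}diphenylsilane | CC1=C(C#C/C(C)=C/CBr)C(C)(C)C[C@H](O[Si](c2ccccc2)(c2ccccc2)C(C)(C)C)C1 | intermediate
23 | [(2E)-5-[(4R)-4-[(tert-butyldiphenylsilyl)oxy]-2,6,6-trimethylcyclohex-1-en-1-yl]-3-methylpent-2-en-4-yn-1-yl]triphenylphosphonium bromide | [Br-].CC1=C(C#C/C(C)=C/C[P+](c2ccccc2)(c2ccccc2)c2ccccc2)C(C)(C)C[C@H](O[Si](c2ccccc2)(c2ccccc2)C(C)(C)C)C1 | intermediate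
24 | β-cyclocitral (2,6,6-trimethylcyclohex-1-ene-1-carbaldehyde) | CC1=C(C=O)C(C)(C)CCC1 | starting material
25 | β-cyclogeraniol [(2,6,6-trimethylcyclohex-1-en-1-yl)methanol] | CC1=C(CO)C(C)(C)CCC1 | intermediate
26 | [(1S,6S)-2,2,6-trimethyl-7-oxabicyclo[4.1.0]heptan-1-yl]methanol | OC[C@]12O[C@@]1(C)CCCC2(C)C | intermediate
27 | (1R,6S)-2,2,6-trimethyl-7-oxabicyclo[4.1.0]heptane-1-carbaldehyde | O=C[C@]12O[C@@]1(C)CCCC2(C)C | intermediate
28 | triethyl 3-methyl-4-phosphonocrotonate (ethyl 4-(diethoxyphosphoryl)-3-methylbut-2-enoate) | CCOC(=O)C=C(C)CP(=O)(OCC)OCC | starting material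
29 | ethyl (2E,4E)-3-methyl-5-[(1R,6S)-2,2,6-trimethyl-7-oxabicyclo[4.1.0]heptan-1-yl]penta-2,4-dienoate | CCOC(=O)/C=C(C)/C=C/[C@]12O[C@@]1(C)CCCC2(C)C | intermediate
30 | ethyl (2E,4E)-5-[(1R,2R)-1,2-dihydroxy-2,6,6-trimethylcyclohexyl]-3-methylpenta-2,4-dienoate | CCOC(=O)/C=C(C)/C=C/[C@@]1(O)C(C)(C)CCC[C@@]1(C)O | intermediate
31 | (1R,2R)-1-[(1E,3E)-5-hydroxy-3-methylpenta-1,3-dien-1-yl]-2,6,6-trimethylcyclohexane-1,2-diol | OC/C=C(C)/C=C/[C@@]1(O)C(C)(C)CCC[C@@]1(C)O | intermediate
32 | (1R,2R)-1-[(1E,3E)-5-bromo-3-methylpenta-1,3-dien-1-yl]-2,6,6-trimethylcyclohexane-1,2-diol | BrC/C=C(C)/C=C/[C@@]1(O)C(C)(C)CCC[C@@]1(C)O | intermediate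
33 | [(2E,4E)-5-[(1R,2R)-1,2-dihydroxy-2,6,6-trimethylcyclohexyl]-3-methylpenta-2,4-dien-1-yl]triphenylphosphonium bromide | [Br-].c1ccccc1[P+](c1ccccc1)(c1ccccc1)C/C=C(C)/C=C/[C@@]1(O)C(C)(C)CCC[C@@]1(C)O | intermediate
34 | (2E,4E,6E)-2,7-dimethylocta-2,4,6-trienedial | O=C/C(C)=C/C=C/C=C(C)/C=O | starting material
35 | {(2E,4E)-5-[(1R,2R)-1,2-dihydroxy-2,6,6-trimethylcyclohexyl]-3-methylpenta-2,4-dien-1-ylidene}triphenyl-λ5-phosphane | c1ccccc1P(c1ccccc1)(c1ccccc1)=C/C=C(C)/C=C/[C@@]1(O)C(C)(C)CCC[C@@]1(C)O | intermediate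
36 | (2E,4E,6E,8E,10E,12E)-13-[(1R,2R)-1,2-dihydroxy-2,6,6-trimethylcyclohexyl]-2,7,11-trimethyltrideca-2,4,6,8,10,12-hexaenal | O=C/C(C)=C/C=C/C=C(C)/C=C/C=C(C)/C=C/[C@@]1(O)C(C)(C)CCC[C@@]1(C)O | intermediate
37 | {(2E)-5-[(4R)-4-[(tert-butyldiphenylsilyl)oxy]-2,6,6-trimethylcyclohex-1-en-1-yl]-3-methylpent-2-en-4-yn-1-ylidene}triphenyl-λ5-phosphane | CC1=C(C#C/C(C)=C/C=P(c2ccccc2)(c2ccccc2)c2ccccc2)C(C)(C)C[C@H](O[Si](c2ccccc2)(c2ccccc2)C(C)(C)C)C1 | intermediate
38 | (3R,5'R,6'R)-3-[(tert-butyldiphenylsilyl)oxy]-7,8-didehydro-5',6'-dihydro-β,β-carotene-5',6'-diol (all-E) | CC1=C(C#C/C(C)=C/C=C/C(C)=C/C=C/C=C(C)/C=C/C=C(C)/C=C/[C@@]2(O)C(C)(C)CCC[C@@]2(C)O)C(C)(C)C[C@H](O[Si](c3ccccc3)(c3ccccc3)C(C)(C)C)C1 | intermediate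
39 | (3R,5'R,6'R)-7,8-didehydro-5',6'-dihydro-β,β-carotene-3,5',6'-triol (all-E) | CC1=C(C#C/C(C)=C/C=C/C(C)=C/C=C/C=C(C)/C=C/C=C(C)/C=C/[C@@]2(O)C(C)(C)CCC[C@@]2(C)O)C(C)(C)C[C@H](O)C1 | target

**Step count and risks**

Total step count: 22. Longest linear sequence: 14 steps (steps 1–12, 21, 22).

Steps most likely to fail:

1. Step 7. The allenylsamarium may be protonated or over-reduced, or the ketone may undergo ketyl coupling, before the hindered C5–C6 bond forms. The fallback forms the same bond by an amine-catalysed aldol ring closure. It sets out from aldehyde 9: Wittig reaction with (methoxymethyl)triphenylphosphonium chloride and KOt-Bu should give the enol ether tert-butyl{[(4R)-8-methoxy-2,6,6-trimethylocta-1,7-dien-4-yl]oxy}diphenylsilane F1. Mild aqueous formic acid then unmasks the homologated aldehyde (R)-5-[(tert-butyldiphenylsilyl)oxy]-3,3,7-trimethyloct-7-enal F2, and ozonolysis gives the keto aldehyde (S)-5-[(tert-butyldiphenylsilyl)oxy]-3,3-dimethyl-7-oxooctanal F3. Piperidinium acetate should effect the enamine aldol condensation, in which C6 as the aldehyde α-carbon attacks the C5 ketone, to (R)-4-[(tert-butyldiphenylsilyl)oxy]-2,6,6-trimethylcyclohex-1-ene-1-carbaldehyde F4. Seyferth–Gilbert homologation with the Ohira–Bestmann reagent (K2CO3, MeOH) brings the sequence back to the route at alkyne 18.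

2. Step 8. Regiocontrol of the elimination may be lost (proton loss toward C4 or the C5 methyl group), or the C5 cation may react in other acid-promoted ways. The fallback forms C5=C6 directly by reductive carbonyl coupling, with no elimination. It sets out from aldehyde 9: addition of lithium (trimethylsilyl)acetylide (via alkoxide 11) and protonation gives the propargylic alcohol (6R)-6-[(tert-butyldiphenylsilyl)oxy]-4,4,8-trimethyl-1-(trimethylsilyl)non-8-en-1-yn-3-ol F5. Dess–Martin oxidation gives the ynone (R)-6-[(tert-butyldiphenylsilyl)oxy]-4,4,8-trimethyl-1-(trimethylsilyl)non-8-en-1-yn-3-one F6, and ozonolysis gives the diketone (S)-6-[(tert-butyldiphenylsilyl)oxy]-4,4-dimethyl-1-(trimethylsilyl)non-1-yne-3,8-dione F7. Intramolecular McMurry coupling with low-valent titanium (TiCl3, Zn(Cu), DME, reflux, slow addition) comes back to the route at enyne 17.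

3. Step 17. The C5' cation may lose a proton to an allylic alcohol instead of being trapped by water, or the epoxide may open at the allylic C6'–O bond with loss of configuration or cyclic ether formation. The fallback hydrolyses before the side chain is attached, when C6' carries only a CH2OH group. It sets out from epoxy alcohol 26: aqueous HClO4 in THF should give the triol (1S,2R)-1-(hydroxymethyl)-2,6,6-trimethylcyclohexane-1,2-diol F8. TEMPO with PhI(OAc)2 oxidises the primary hydroxyl to (1R,2R)-1,2-dihydroxy-2,6,6-trimethylcyclohexane-1-carbaldehyde F9. Horner–Wadsworth–Emmons reaction with 28 under LiCl/DBU (a mild base, chosen to avoid α-ketol rearrangement) comes back to the route at diol ester 30.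

**Further compounds**

F1 | step 7 | tert-butyl{[(4R)-8-methoxy-2,6,6-trimethylocta-1,7-dien-4-yl]oxy}diphenylsilane (E/Z mixture) | COC=CC(C)(C)C[C@H](O[Si](c1ccccc1)(c1ccccc1)C(C)(C)C)CC(C)=C
F2 | step 7 | (R)-5-[(tert-butyldiphenylsilyl)oxy]-3,3,7-trimethyloct-7-enal | O=CCC(C)(C)C[C@H](O[Si](c1ccccc1)(c1ccccc1)C(C)(C)C)CC(C)=C
F3 | step 7 | (S)-5-[(tert-butyldiphenylsilyl)oxy]-3,3-dimethyl-7-oxooctanal | O=CCC(C)(C)C[C@H](O[Si](c1ccccc1)(c1ccccc1)C(C)(C)C)CC(C)=O
F4 | step 7 | (R)-4-[(tert-butyldiphenylsilyl)oxy]-2,6,6-trimethylcyclohex-1-ene-1-carbaldehyde | CC1=C(C=O)C(C)(C)C[C@H](O[Si](c2ccccc2)(c2ccccc2)C(C)(C)C)C1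
F5 | step 8 | (6R)-6-[(tert-butyldiphenylsilyl)oxy]-4,4,8-trimethyl-1-(trimethylsilyl)non-8-en-1-yn-3-ol (both C3 epimers) | C[Si](C)(C)C#CC(O)C(C)(C)C[C@H](O[Si](c1ccccc1)(c1ccccc1)C(C)(C)C)CC(C)=C
F6 | step 8 | (R)-6-[(tert-butyldiphenylsilyl)oxy]-4,4,8-trimethyl-1-(trimethylsilyl)non-8-en-1-yn-3-one | C[Si](C)(C)C#CC(=O)C(C)(C)C[C@H](O[Si](c1ccccc1)(c1ccccc1)C(C)(C)C)CC(C)=C
F7 | step 8 | (S)-6-[(tert-butyldiphenylsilyl)oxy]-4,4-dimethyl-1-(trimethylsilyl)non-1-yne-3,8-dione | C[Si](C)(C)C#CC(=O)C(C)(C)C[C@H](O[Si](c1ccccc1)(c1ccccc1)C(C)(C)C)CC(C)=O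
F8 | step 17 | (1S,2R)-1-(hydroxymethyl)-2,6,6-trimethylcyclohexane-1,2-diol | OC[C@@]1(O)C(C)(C)CCC[C@@]1(C)O
F9 | step 17 | (1R,2R)-1,2-dihydroxy-2,6,6-trimethylcyclohexane-1-carbaldehyde | O=C[C@@]1(O)C(C)(C)CCC[C@@]1(C)O
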